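## Retrosynthetic overview

1. The target comes from the tetra-MOM-protected (R)-ketol by acid removal of the four MOM groups as the last step.
2. Key disconnection: the Cα–O bond. It is made enantioselectively on the tetra-MOM chalcone by conjugate hydride delivery followed by oxygen transfer from nitrosobenzene under a chiral silver catalyst, with N–O cleavage in the same flask.
3. The chalcone comes from a Claisen–Schmidt condensation of the ring A methyl ketone with the ring B aldehyde.
4. Ring A ketone: 2,4-dihydroxyacetophenone, C-3 prenylation, then MOM protection. Ring B aldehyde: 3-bromo-4,5-dihydroxybenzaldehyde, MOM protection, then Stille prenylation.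
5. No ring is formed in the route; both benzene rings are bought intact.

The route is written for the enantiomer of BINAP that gives the (R)-configured C–O bond in the new step; since the reaction is new, the sense of induction must be checked on the first run (Mosher ester of the protected ketol).

Abbreviations: MOM = methoxymethyl; prenyl = 3-methylbut-2-en-1-yl.

## Route

Step 1
Reactants: 1 1-(2,4-dihydroxyphenyl)ethan-1-one (2,4-dihydroxyacetophenone)
Product: 2 1-[2,4-dihydroxy-3-(3-methylbut-2-en-1-yl)phenyl]ethan-1-one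
Conditions: prenyl bromide (1.0 equiv), KOH (10% aq), 0 °C to rt; silica chromatography
Reagents that add atoms: prenyl bromide, CC(C)=CCBr
Why: Nuclear prenylation (C-alkylation of an ambident resorcinol-type phenolate): in water the phenolate oxygens are hydrogen-bonded and the allylic bromide is attacked mainly by C-3, the carbon flanked by both oxygens; the 5-prenyl and O-prenyl isomers are removed on silica (about 30% of 2 expected).

Step 2
Reactants: 2 1-[2,4-dihydroxy-3-(3-methylbut-2-en-1-yl)phenyl]ethan-1-one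
Product: 3 1-[2,4-bis(methoxymethoxy)-3-(3-methylbut-2-en-1-yl)phenyl]ethan-1-one
Conditions: NaH (2.2 equiv), MOMCl (2.5 equiv), DMF, 0 °C to rt
Reagents that add atoms: chloromethyl methyl ether (MOMCl), COCCl
Why: Williamson-type O-alkylation of both phenoxides (NaH is needed to break the hydrogen bond of the 2-OH to the ketone); full protection prevents quenching of the later enolate and flavanone closure.

Step 3
Reactants: 4 3-bromo-4,5-dihydroxybenzaldehyde
Product: 5 3-bromo-4,5-bis(methoxymethoxy)benzaldehyde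
Conditions: MOMCl (2.5 equiv), K2CO3, acetone, rt to 50 °C
Reagents that add atoms: chloromethyl methyl ether (MOMCl), COCCl
Why: Williamson-type O-alkylation of the catechol under mild carbonate conditions; the non-enolisable aldehyde and the aryl bromide are untouched.

Step 4
Reactants: 5 3-bromo-4,5-bis(methoxymethoxy)benzaldehyde
Product: 6 3,4-bis(methoxymethoxy)-5-(3-methylbut-2-en-1-yl)benzaldehyde
Conditions: tributyl(3-methylbut-2-en-1-yl)stannane (1.2 equiv), Pd(PPh3)4 (5 mol%), DMF, 100 °C
Reagents that add atoms: tributyl(3-methylbut-2-en-1-yl)stannane, CC(C)=CC[Sn](CCCC)(CCCC)CCCC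
Why: Migita–Kosugi–Stille coupling; the prenyl group is transferred through its unsubstituted terminus to give the linear prenyl arene, and the neutral conditions tolerate the aldehyde and the MOM ethers.

Step 5
Reactants: 3 1-[2,4-bis(methoxymethoxy)-3-(3-methylbut-2-en-1-yl)phenyl]ethan-1-one; 6 3,4-bis(methoxymethoxy)-5-(3-methylbut-2-en-1-yl)benzaldehyde
Product: 7 (2E)-1-[2,4-bis(methoxymethoxy)-3-(3-methylbut-2-en-1-yl)phenyl]-3-[3,4-bis(methoxymethoxy)-5-(3-methylbut-2-en-1-yl)phenyl]prop-2-en-1-one
Conditions: KOH, EtOH/H2O, 0 °C to rt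
Reagents that add atoms: none
Why: Claisen–Schmidt aldol condensation; only the methyl ketone can enolise, the aldehyde cannot, and E1cB dehydration gives the (E)-enone.

Step 6
Reactants: 7 (2E)-1-[2,4-bis(methoxymethoxy)-3-(3-methylbut-2-en-1-yl)phenyl]-3-[3,4-bis(methoxymethoxy)-5-(3-methylbut-2-en-1-yl)phenyl]prop-2-en-1-one
Product: 11 (2R)-1-[2,4-bis(methoxymethoxy)-3-(3-methylbut-2-en-1-yl)phenyl]-3-[3,4-bis(methoxymethoxy)-5-(3-methylbut-2-en-1-yl)phenyl]-2-hydroxypropan-1-one, via tributyltin enolate 8 (not isolated), via N-stannyl anilinooxy ketone 9 (not isolated), via anilinooxy ketone 10 (not isolated)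
Conditions: Bu3SnH (1.0 equiv), AIBN (5 mol%), THF, 65 °C; then AgOTf/BINAP (1:1, 10 mol%, the BINAP enantiomer that delivers 2R), PhNO (1.0 equiv, slow addition), THF, −78 °C; then MeOH, PhNO (1.1 equiv), CuSO4 (0.3 equiv), 0 °C; KF (aq) work-up
Reagents that add atoms: nitrosobenzene, O=Nc1ccccc1
Why: Proposed new method: a one-flask reductive, catalytic enantioselective O-nitroso aldol of an enone. Radical-chain 1,4-hydrostannation (Bu3Sn radical adds to the carbonyl oxygen, the delocalised radical takes hydrogen at the benzylic β-carbon) gives the (Z)-tributyltin enolate 8 regiospecifically and leaves the isolated prenyl alkenes alone; the 1:1 AgOTf–BINAP complex then transmetalates 8 to a BINAP-bound silver enolate (or binds PhN=O at nitrogen), and the enolate α-carbon attacks the nitroso oxygen inside the chiral pocket, which forms the Cα–O bond and sets the (R) centre; methanolysis of the N–Sn bond and N–O heterolysis by a second equivalent of PhNO with CuSO4 free the alcohol without touching the stereocentre. The closest known reaction type is the AgOTf–BINAP-catalysed O-selective nitroso aldol of preformed tin enolates of simple ketones, with catalytic CuSO4 in MeOH for N–O cleavage; new here are the generation of the enolate by conjugate reduction of the enone in the same flask and the acyclic, β-aryl, polyoxygenated, prenylated substrate.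

Step 7
Reactants: 11 (2R)-1-[2,4-bis(methoxymethoxy)-3-(3-methylbut-2-en-1-yl)phenyl]-3-[3,4-bis(methoxymethoxy)-5-(3-methylbut-2-en-1-yl)phenyl]-2-hydroxypropan-1-one
Product: 12 (2R)-1-[2,4-dihydroxy-3-(3-methylbut-2-en-1-yl)phenyl]-3-[3,4-dihydroxy-5-(3-methylbut-2-en-1-yl)phenyl]-2-hydroxypropan-1-one
Conditions: HCl (1.25 M in MeOH, cat.), MeOH, 0 °C to rt, under argon
Reagents that add atoms: none
Why: Acid-catalysed transacetalisation of the four aryl MOM ethers to dimethoxymethane; dilute methanolic HCl at or below room temperature is too weak to cyclise the ortho-prenyl phenols to chromans or to enolise the ketol, so C-2 stays (R).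

## Compound list

1 | 1-(2,4-dihydroxyphenyl)ethan-1-one | CC(=O)c1ccc(O)cc1O | starting material
2 | 1-[2,4-dihydroxy-3-(3-methylbut-2-en-1-yl)phenyl]ethan-1-one | CC(=O)c1ccc(O)c(CC=C(C)C)c1O | intermediate
3 | 1-[2,4-bis(methoxymethoxy)-3-(3-methylbut-2-en-1-yl)phenyl]ethan-1-one | CC(=O)c1ccc(OCOC)c(CC=C(C)C)c1OCOC | intermediate
4 | 3-bromo-4,5-dihydroxybenzaldehyde | O=Cc1cc(O)c(O)c(Br)c1 | starting material
5 | 3-bromo-4,5-bis(methoxymethoxy)benzaldehyde | O=Cc1cc(OCOC)c(OCOC)c(Br)c1 | intermediate
6 | 3,4-bis(methoxymethoxy)-5-(3-methylbut-2-en-1-yl)benzaldehyde | O=Cc1cc(OCOC)c(OCOC)c(CC=C(C)C)c1 | intermediate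
7 | (2E)-1-[2,4-bis(methoxymethoxy)-3-(3-methylbut-2-en-1-yl)phenyl]-3-[3,4-bis(methoxymethoxy)-5-(3-methylbut-2-en-1-yl)phenyl]prop-2-en-1-one | COCOc1ccc(C(=O)/C=C/c2cc(OCOC)c(OCOC)c(CC=C(C)C)c2)c(OCOC)c1CC=C(C)C | intermediate
8 | tributyl{[(1Z)-1-[2,4-bis(methoxymethoxy)-3-(3-methylbut-2-en-1-yl)phenyl]-3-[3,4-bis(methoxymethoxy)-5-(3-methylbut-2-en-1-yl)phenyl]prop-1-en-1-yl]oxy}stannane (O-bound form of the tin enolate) | CCCC[Sn](CCCC)(CCCC)O/C(=C\Cc1cc(OCOC)c(OCOC)c(CC=C(C)C)c1)c1ccc(OCOC)c(CC=C(C)C)c1OCOC | intermediate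
9 | (2R)-1-[2,4-bis(methoxymethoxy)-3-(3-methylbut-2-en-1-yl)phenyl]-3-[3,4-bis(methoxymethoxy)-5-(3-methylbut-2-en-1-yl)phenyl]-2-{[phenyl(tributylstannyl)amino]oxy}propan-1-one | COCOc1ccc(C(=O)[C@H](ON(c3ccccc3)[Sn](CCCC)(CCCC)CCCC)Cc2cc(OCOC)c(OCOC)c(CC=C(C)C)c2)c(OCOC)c1CC=C(C)C | intermediate
10 | (2R)-1-[2,4-bis(methoxymethoxy)-3-(3-methylbut-2-en-1-yl)phenyl]-3-[3,4-bis(methoxymethoxy)-5-(3-methylbut-2-en-1-yl)phenyl]-2-[(phenylamino)oxy]propan-1-one | COCOc1ccc(C(=O)[C@H](ONc3ccccc3)Cc2cc(OCOC)c(OCOC)c(CC=C(C)C)c2)c(OCOC)c1CC=C(C)C | intermediate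
11 | (2R)-1-[2,4-bis(methoxymethoxy)-3-(3-methylbut-2-en-1-yl)phenyl]-3-[3,4-bis(methoxymethoxy)-5-(3-methylbut-2-en-1-yl)phenyl]-2-hydroxypropan-1-one | COCOc1ccc(C(=O)[C@H](O)Cc2cc(OCOC)c(OCOC)c(CC=C(C)C)c2)c(OCOC)c1CC=C(C)C | intermediate
12 | (2R)-1-[2,4-dihydroxy-3-(3-methylbut-2-en-1-yl)phenyl]-3-[3,4-dihydroxy-5-(3-methylbut-2-en-1-yl)phenyl]-2-hydroxypropan-1-one | CC(C)=CCc1cc(C[C@@H](O)C(=O)c2ccc(O)c(CC=C(C)C)c2O)cc(O)c1O | target

## Step count and risks

Total steps: 7. Longest linear sequence: 5 (steps 1, 2, 5, 6, 7 or steps 3, 4, 5, 6, 7).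

**Step 6 (the proposed new step).** The risks are an unknown level of enantioselectivity, N- instead of O-attack on the nitroso group, reduction of the silver salt by leftover tin hydride, and a nitroso-ene side reaction at the prenyl groups while excess PhNO is present. The fallback uses known chemistry, sets out from 7 and comes back at 11. Conjugate reduction of 7 with [(Ph3P)CuH]6 (5 mol%), polymethylhydrosiloxane and t-BuOH in toluene at rt spares the prenyl groups and gives the saturated ketone 1-[2,4-bis(methoxymethoxy)-3-(3-methylbut-2-en-1-yl)phenyl]-3-[3,4-bis(methoxymethoxy)-5-(3-methylbut-2-en-1-yl)phenyl]propan-1-one F1. Its (Z)-sodium enolate (NaN(SiMe3)2, THF, −78 °C) is then hydroxylated with (−)-(2S,8aR)-(camphorylsulfonyl)oxaziridine (Davis asymmetric enolate hydroxylation) to give 11. The (−)-reagent is chosen by analogy with propiophenone-type (Z)-enolates, where, as I recall it, the (+)-reagent gives the (S)-ketol in high ee; this choice should be confirmed on the first run.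

**Step 1 (direct C-prenylation).** The risks are a low yield and a difficult separation from the 5-prenyl, O-prenyl and diprenyl isomers. The fallback sets out from 1 and comes back at 2, replacing direct alkylation by a sigmatropic route. The non-chelated 4-OH of 1 is alkylated with 3-chloro-3-methylbut-1-yne (DBU, CuCl2 cat., MeCN, 0 °C) to give 1-[2-hydroxy-4-(2-methylbut-3-yn-2-yloxy)phenyl]ethan-1-one F2. Semi-hydrogenation (H2, Pd on CaCO3 poisoned with Pb(OAc)2, quinoline, EtOAc) gives 1-[2-hydroxy-4-(2-methylbut-3-en-2-yloxy)phenyl]ethan-1-one F3. Aromatic Claisen rearrangement of F3 in N,N-diethylaniline at about 130 °C moves the allyl unit, with inversion, to C-3 and gives 2; C-3 is favoured by the bond fixation of the chelated 2-hydroxy ketone.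

**Step 7 (global MOM removal).** The risks are acid-promoted cyclisation of the ortho-prenyl phenols to dimethylchromans, and acid-catalysed enolisation of the ketol (racemisation or ketol transposition). The fallback sets out from 11 and comes back at 12, and avoids Brønsted acid by going through silyl ethers. Me3SiOTf with 2,2'-bipyridyl in MeCN at 0 °C to rt exchanges each aryl MOM ether for a trimethylsilyl ether and silylates the secondary alcohol. This gives (2R)-1-[2,4-bis(trimethylsilyloxy)-3-(3-methylbut-2-en-1-yl)phenyl]-3-[3,4-bis(trimethylsilyloxy)-5-(3-methylbut-2-en-1-yl)phenyl]-2-(trimethylsilyloxy)propan-1-one F4. Hydrolysis of F4 with water and then aqueous citric acid in MeOH at 0 °C gives 12.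

Further compounds
F1 | step 6 | 1-[2,4-bis(methoxymethoxy)-3-(3-methylbut-2-en-1-yl)phenyl]-3-[3,4-bis(methoxymethoxy)-5-(3-methylbut-2-en-1-yl)phenyl]propan-1-one | COCOc1ccc(C(=O)CCc2cc(OCOC)c(OCOC)c(CC=C(C)C)c2)c(OCOC)c1CC=C(C)C
F2 | step 1 | 1-[2-hydroxy-4-(2-methylbut-3-yn-2-yloxy)phenyl]ethan-1-one | CC(=O)c1ccc(OC(C)(C)C#C)cc1O
F3 | step 1 | 1-[2-hydroxy-4-(2-methylbut-3-en-2-yloxy)phenyl]ethan-1-one | CC(=O)c1ccc(OC(C)(C)C=C)cc1O
F4 | step 7 | (2R)-1-[2,4-bis(trimethylsilyloxy)-3-(3-methylbut-2-en-1-yl)phenyl]-3-[3,4-bis(trimethylsilyloxy)-5-(3-methylbut-2-en-1-yl)phenyl]-2-(trimethylsilyloxy)propan-1-one | C[Si](C)(C)Oc1ccc(C(=O)[C@H](O[Si](C)(C)C)Cc2cc(O[Si](C)(C)C)c(O[Si](C)(C)C)c(CC=C(C)C)c2)c(O[Si](C)(C)C)c1CC=C(C)C
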